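All runs were computed for an exercise, noise included.

The pitfall is to take the split from the earliest readings: Wednesday's first 15% side product against 5% target suggests a ratio of 3.00, yet each reading scatters by 2 percentage points.

| flask | starting material | protic impurity | remark | time |
|---|---|---|---|---|
| Wednesday's | 0.050 M | 2.5 mM | the very flask that is asked about, followed so far |  |
| Thursday's | 0.050 M | 1.7 mM | run made earlier |  |
| flask | 0.050 M | 2.50 mM |  | 2.5 min |

| run | time / s | starting material / % | target / % | over-reaction product / % | side product / % |
|---|---|---|---|---|---|
| Wednesday's | 10.0 | 75 | 5 | 0 | 15 |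
| Wednesday's | 12.0 | 72 | 7 | 0 | 19 |
| Wednesday's | 20.0 | 60 | 12 | 0 | 28 |
| Wednesday's | 30.0 | 44 | 19 | 1 | 32 |
| Thursday's | 10.0 | 80 | 8 | 0 | 9 |
| Thursday's | 15.0 | 69 | 9 | 3 | 20 |
| Thursday's | 25.0 | 50 | 16 | 0 | 31 |
| Thursday's | 40.0 | 40 | 21 | 0 | 36 |
| Thursday's | 50.0 | 31 | 23 | 3 | 45 |
| Thursday's | 60.0 | 20 | 25 | 1 | 50 |

(standard deviation of a reading: 2 percentage points)

- where most of what was charged as starting material, at 2.5 min is found (side product / starting material / target / over-reaction product)
- the largest share itself, whichever of these holds it, in percent of the starting material charged

- a reading or a percentage of target counts all its forms, free or not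

This reckoning counts turnovers, beginning with the clock of starting material.

1. Starting material. Thursday's last reading, 20% left after 60.0 s, gives a first-order constant k = 0.0268 s⁻¹, so one mean life is 37.3 s. Wednesday's last reading gives 0.0274 s⁻¹, much the same, although Wednesday's flask was charged with 2.5 mM protic impurity against Thursday's 1.7 mM.

2. The asked time. Over 2.5 min the flask should run n = 4.02 turnovers, n being the elapsed time counted in mean lives of starting material, so exp(-n) = 1.79% of it should remain.

3. The branches. The split is best read late, because Thursday's last reading has 80.0% converted, more than Wednesday's 56.0%. There 50% side product gives a selectivity s = 62.5% of what has converted.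

4. The over-reaction product. Over-reaction product stands at 1% in Thursday's last reading, inside the scatter, and is taken to draw on target. Side product is therefore reckoned as s(1 - exp(-n)) = 61.4%, and at more than half of the charge it should hold the largest share.

The forecast names side product at 62%, against the 61.4% reckoned here, on the ground that “Side product and target grow in parallel at about 2:1 in both runs”.

The flask gives side product at 62.0%.

    starting material → side product (k = 0.0163 s⁻¹)
    starting material → target (k = 0.00806 s⁻¹)
    crystals ⇌ target, rate k3*(cs3 - [target]) while solid is left; crystals form when [target] > cs3 (solubility = 21.0 mM, k = 0.0820 s⁻¹)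
    starting material + protic impurity → quenched substrate (k = 2.68 M⁻¹ s⁻¹)
    target → over-reaction product (k = 3.49 × 10⁻⁴ s⁻¹)

Moved alone from Thursday's last reading, taken without scatter, the impurity shifts side product from 49.8% to 49.1%, whereas the time takes it to 63.0%. The 1.79% of starting material counted from n stands against 2.41% in the flask. The same flask stopped at 1.5 min has run 2.41 turnovers, which gives 56.9% side product, and it holds 56.6%.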